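The synthesis stands or falls with one disconnection: the benzene ring of the lactone is not bought but assembled. That ring (C4a, C5, C6, C7, C8, C8a in isochroman-1-one numbering) is a resorcylate, with hydroxyls on C6 and C8, the C1 carbonyl attached to C8a and the C4 methylene to C4a, which maps onto an alk-2-ynoate plus a 1,1-dialkoxy-3-silyloxybuta-1,3-diene. A single thermal [4+2] cycloaddition with loss of methanol forges C4a–C5 and C8–C8a and sets all six ring substituents. Its precursor is an acyclic δ-silyloxy ynoate already holding both stereocentres, one from (S)-propylene oxide, one from a hydrolytic kinetic resolution; lactonisation and one chelation-directed O-demethylation finish.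

Key step: step 9

Remark: the target SMILES is read as (3R)-6,8-dihydroxy-3-[(10S)-10-methoxyundecyl]isochroman-1-one. The hydrolytic kinetic resolution is assumed to follow its usual sense for alkyl oxiranes, the (R,R)-catalyst leaving the (R)-epoxide unreacted.

**Step 1**
Reactants: 1 (S)-propylene oxide; 2 10-bromodec-1-ene
Product: 4 (2S)-tridec-12-en-2-ol, via dec-9-en-1-ylmagnesium bromide 3 (not isolated)
Conditions: 2, Mg, THF, rt; then CuI (10 mol %), 1, THF, −30 → 0 °C; aq. NH4Cl
Reagents that add atoms: none
Why: Copper-catalysed Grignard opening of a terminal epoxide proceeds by SN2 attack at the unsubstituted carbon, so the C–O stereocentre of 1 is carried unchanged into 4 as the (S)-carbinol that becomes C10 of the side chain (chiral-pool control).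

**Step 2**
Reactants: 4 (2S)-tridec-12-en-2-ol
Product: 5 (12S)-12-methoxytridec-1-ene
Conditions: NaH, MeI, THF, 0 °C → rt
Reagents that add atoms: iodomethane, CI
Why: Williamson ether synthesis on the sodium alkoxide forms the methyl ether without touching the C–O bond of the stereocentre, and the terminal alkene is inert.

**Step 3**
Reactants: 5 (12S)-12-methoxytridec-1-ene
Product: 6 2-[(10S)-10-methoxyundecyl]oxirane (both C2 epimers)
Conditions: mCPBA, NaHCO3, CH2Cl2, 0 °C → rt
Reagents that add atoms: 3-chloroperoxybenzoic acid (mCPBA), O=C(OO)c1cccc(Cl)c1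
Why: Prilezhaev epoxidation of the monosubstituted alkene leaves the ether alone; the distant stereocentre gives no facial control, so both C2 epimers are expected and are sorted in step 4.

**Step 4**
Reactants: 6 2-[(10S)-10-methoxyundecyl]oxirane (both C2 epimers)
Product: 7 (2R)-2-[(10S)-10-methoxyundecyl]oxirane
Conditions: (R,R)-(salen)Co(OAc) (0.5 mol %; trivalent cobalt; salen = dianion of N,N'-bis(3,5-di-tert-butylsalicylidene)-(1R,2R)-cyclohexane-1,2-diamine), H2O (0.55 equiv), THF (minimal), 0 °C → rt; chromatography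
Reagents that add atoms: none
Why: Jacobsen hydrolytic kinetic resolution, in which the chiral cobalt salen catalyst hydrates the (2S)-epimer at its terminal carbon much faster than the (2R)-epimer, should leave 7 with the future C3 configuration set by catalyst control, the polar diol being removed by chromatography.

**Step 5**
Reactants: 7 (2R)-2-[(10S)-10-methoxyundecyl]oxirane; 8 methyl propiolate
Product: 10 methyl (5R,15S)-5-hydroxy-15-methoxyhexadec-2-ynoate, via methyl 3-lithiopropiolate 9 (not isolated)
Conditions: 8 (2.5 equiv), n-BuLi, THF, −78 °C; BF3·OEt2; then 7, −78 °C; H2O quench at −78 °C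
Reagents that add atoms: none
Why: Yamaguchi–Hirao alkynylation, in which the BF3-activated epoxide is opened at its CH2 terminus by the lithium acetylide at −78 °C, forms the alkyne–CH2 bond and leaves the (R) C–O centre intact.

**Step 6**
Reactants: 10 methyl (5R,15S)-5-hydroxy-15-methoxyhexadec-2-ynoate
Product: 11 methyl (5R,15S)-5-(tert-butyldimethylsilyloxy)-15-methoxyhexadec-2-ynoate
Conditions: TBSOTf, 2,6-lutidine, CH2Cl2, −78 → 0 °C
Reagents that add atoms: tert-butyldimethylsilyl trifluoromethanesulfonate, CC(C)(C)[Si](C)(C)OS(=O)(=O)C(F)(F)F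
Why: Silylation of the secondary alcohol with a silyl triflate and the hindered, non-nucleophilic base 2,6-lutidine gives the TBS ether without conjugate addition to the ynoate, so that no protic group meets the ketene acetal in step 9.

**Step 7**
Reactants: 12 1,1-dimethoxyethene; 13 acetyl chloride
Product: 14 4,4-dimethoxybut-3-en-2-one
Conditions: Et3N, Et2O, 0 °C → rt (13 added slowly to 12 and the amine)
Reagents that add atoms: none
Why: C-acylation of the electron-rich ketene acetal by the acid chloride, followed by loss of HCl to the amine (ketene-acetal acylation), should give the acylketene acetal.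

**Step 8**
Reactants: 14 4,4-dimethoxybut-3-en-2-one
Product: 15 1,1-dimethoxy-3-(trimethylsilyloxy)buta-1,3-diene
Conditions: TMSOTf, Et3N, Et2O, 0 °C; filtration under Ar, distillation under reduced pressure, used at once
Reagents that add atoms: trimethylsilyl trifluoromethanesulfonate, C[Si](C)(C)OS(=O)(=O)C(F)(F)F
Why: Soft enolisation of the methyl ketone, its only enolisable position, with the silyl triflate and Et3N gives the cross-conjugated silyl enol ether (silyl enol ether formation).

**Step 9**
Reactants: 11 methyl (5R,15S)-5-(tert-butyldimethylsilyloxy)-15-methoxyhexadec-2-ynoate; 15 1,1-dimethoxy-3-(trimethylsilyloxy)buta-1,3-diene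
Product: 18 methyl 2-[(2R,12S)-2-(tert-butyldimethylsilyloxy)-12-methoxytridecyl]-4-hydroxy-6-methoxybenzoate, via dimethoxycyclohexadiene cycloadduct 16 (not isolated), via aryl trimethylsilyl ether 17 (not isolated)
Conditions: 15 (3 equiv), toluene (concentrated), 120 °C, sealed tube, Ar; then 0.1 M HCl, THF, 0 °C
Reagents that add atoms: none
Why: The diene is electron-rich and nucleophilic at its CH2 terminus while the ynoate is electrophilic at its β-carbon, so a concerted but asynchronous normal-demand [4+2] cycloaddition joins the diene CH2 to the β-carbon (C4a–C5) and the acetal carbon to the α-carbon (C8–C8a) to give cyclohexa-1,4-diene 16. Adduct 16 then loses methanol from the acetal carbon to reach aromatic silyl ether 17, whose Si–O bond is hydrolysed on work-up. The closest known reaction type is the Diels–Alder benzannulation of 1,1-dialkoxy-3-silyloxybuta-1,3-dienes with alk-2-ynoates to give 2-alkyl-4-hydroxy-6-alkoxybenzoates. The one ring closed, the six-membered carbocycle, is formed by intermolecular cycloaddition in which both ring bonds arise in one pericyclic event. No stereocentre is created, and the silyl ether centre of 11 lies two atoms from the alkyne and is not touched. The selectivity needed is regiochemical (ester flanked by OMe and the side arm) and is secured by the matched polarity of the two partners, while the TBS ether keeps the ketene acetal away from any protic group.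

**Step 10**
Reactants: 18 methyl 2-[(2R,12S)-2-(tert-butyldimethylsilyloxy)-12-methoxytridecyl]-4-hydroxy-6-methoxybenzoate
Product: 20 (3R)-6-hydroxy-8-methoxy-3-[(10S)-10-methoxyundecyl]isochroman-1-one, via desilylated hydroxy ester 19 (not isolated)
Conditions: TsOH·H2O (0.2 equiv), MeOH, rt; then solvent switch to toluene, 80 °C
Reagents that add atoms: none
Why: Acid-catalysed methanolysis of the TBS ether frees the C3 hydroxyl, which on heating attacks the neighbouring methyl ester in an intramolecular transesterification (lactonisation to the six-membered ring) that does not break the C3–O bond, so the (R) configuration is retained.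

**Step 11**
Reactants: 20 (3R)-6-hydroxy-8-methoxy-3-[(10S)-10-methoxyundecyl]isochroman-1-one
Product: 21 (3R)-6,8-dihydroxy-3-[(10S)-10-methoxyundecyl]isochroman-1-one
Conditions: BCl3 (3 equiv), CH2Cl2, −78 → −20 °C; then H2O
Reagents that add atoms: none
Why: Chelation-directed Lewis-acid ether cleavage: BCl3 bridges the lactone carbonyl and the peri C8 methoxy oxygen, chloride removes that methyl group by SN2, and the unchelated secondary alkyl methyl ether and the lactone should be left alone at low temperature.

**Compound list**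

1 | (S)-propylene oxide [(2S)-2-methyloxirane] | C[C@H]1CO1 | starting material
2 | 10-bromodec-1-ene | BrCCCCCCCCC=C | starting material
3 | dec-9-en-1-ylmagnesium bromide | Br[Mg]CCCCCCCCC=C | intermediate
4 | (2S)-tridec-12-en-2-ol | O[C@@H](C)CCCCCCCCCC=C | intermediate
5 | (12S)-12-methoxytridec-1-ene | CO[C@@H](C)CCCCCCCCCC=C | intermediate
6 | 2-[(10S)-10-methoxyundecyl]oxirane, both C2 epimers | CO[C@@H](C)CCCCCCCCCC1CO1 | intermediate
7 | (2R)-2-[(10S)-10-methoxyundecyl]oxirane | CO[C@@H](C)CCCCCCCCC[C@@H]1CO1 | intermediate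
8 | methyl propiolate | C#CC(=O)OC | starting material
9 | methyl 3-lithioprop-2-ynoate | [Li]C#CC(=O)OC | intermediate
10 | methyl (5R,15S)-5-hydroxy-15-methoxyhexadec-2-ynoate | CO[C@@H](C)CCCCCCCCC[C@@H](O)CC#CC(=O)OC | intermediate
11 | methyl (5R,15S)-5-(tert-butyldimethylsilyloxy)-15-methoxyhexadec-2-ynoate | CO[C@@H](C)CCCCCCCCC[C@@H](O[Si](C)(C)C(C)(C)C)CC#CC(=O)OC | intermediate
12 | 1,1-dimethoxyethene | C=C(OC)OC | starting material
13 | acetyl chloride | CC(=O)Cl | starting material
14 | 4,4-dimethoxybut-3-en-2-one | CC(=O)C=C(OC)OC | intermediate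
15 | 1,1-dimethoxy-3-(trimethylsilyloxy)buta-1,3-diene | COC(OC)=CC(=C)O[Si](C)(C)C | intermediate
16 | methyl 2-[(2R,12S)-2-(tert-butyldimethylsilyloxy)-12-methoxytridecyl]-6,6-dimethoxy-4-(trimethylsilyloxy)cyclohexa-1,4-diene-1-carboxylate | CO[C@@H](C)CCCCCCCCC[C@@H](O[Si](C)(C)C(C)(C)C)CC1=C(C(=O)OC)C(OC)(OC)C=C(O[Si](C)(C)C)C1 | intermediate
17 | methyl 2-[(2R,12S)-2-(tert-butyldimethylsilyloxy)-12-methoxytridecyl]-6-methoxy-4-(trimethylsilyloxy)benzoate | CO[C@@H](C)CCCCCCCCC[C@@H](O[Si](C)(C)C(C)(C)C)Cc1cc(O[Si](C)(C)C)cc(OC)c1C(=O)OC | intermediate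
18 | methyl 2-[(2R,12S)-2-(tert-butyldimethylsilyloxy)-12-methoxytridecyl]-4-hydroxy-6-methoxybenzoate | CO[C@@H](C)CCCCCCCCC[C@@H](O[Si](C)(C)C(C)(C)C)Cc1cc(O)cc(OC)c1C(=O)OC | intermediate
19 | methyl 4-hydroxy-2-[(2R,12S)-2-hydroxy-12-methoxytridecyl]-6-methoxybenzoate | CO[C@@H](C)CCCCCCCCC[C@@H](O)Cc1cc(O)cc(OC)c1C(=O)OC | intermediate
20 | (3R)-6-hydroxy-8-methoxy-3-[(10S)-10-methoxyundecyl]isochroman-1-one | CO[C@@H](C)CCCCCCCCC[C@@H]1Cc2cc(O)cc(OC)c2C(=O)O1 | intermediate
21 | (3R)-6,8-dihydroxy-3-[(10S)-10-methoxyundecyl]isochroman-1-one | CO[C@@H](C)CCCCCCCCC[C@@H]1Cc2cc(O)cc(O)c2C(=O)O1 | target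

**Step count and risk**

Total step count: 11. Longest linear sequence: 9 steps (steps 1 to 6, then 9, 10 and 11); the diene branch has 2 steps (7 and 8).

The three steps most likely to fail, in order of risk:

Step 9. The cycloaddition may be slower than the thermal and hydrolytic decay of the ketene-acetal diene, because the ynoate is activated by one ester only and carries a β-alkyl group; loss of methanol may also stop short of the arene. The fallback buys the ring instead of building it; it sets out from 7 and rejoins the route at 21. Commercial 1-bromo-3,5-bis(benzyloxy)benzene (Brc1cc(OCc2ccccc2)cc(OCc2ccccc2)c1) is converted with Mg in THF into 3,5-bis(benzyloxy)phenylmagnesium bromide F1. With CuI catalysis this should open 7 at its CH2 terminus to give (2R,12S)-1-[3,5-bis(benzyloxy)phenyl]-12-methoxytridecan-2-ol F2. NBS in MeCN at 0 °C should brominate the ring carbon ortho to the side chain and para to a benzyloxy group, giving (2R,12S)-1-[3,5-bis(benzyloxy)-2-bromophenyl]-12-methoxytridecan-2-ol F3. Palladium-catalysed carbonylative lactonisation (CO 1 atm, Pd(OAc)2, Xantphos, Et3N, toluene, 100 °C) would then close the lactone to (3R)-6,8-bis(benzyloxy)-3-[(10S)-10-methoxyundecyl]isochroman-1-one F4. Hydrogenolysis (H2, Pd/C, EtOAc) removes both benzyl groups, spares the aliphatic methyl ether and the non-benzylic lactone C–O bond, and gives 21.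

Step 5. The lithiated propiolate may decompose or add to itself before it meets the epoxide, and BF3 may rearrange the epoxide or open it with fluoride. The fallback installs the ester after the C–C bond; it sets out from 7 and returns at 11. Lithium acetylide–ethylenediamine complex in DMSO at rt opens 7 at CH2 to give (4R,14S)-14-methoxypentadec-1-yn-4-ol F5. TBSCl and imidazole in DMF give tert-butyl{[(4R,14S)-14-methoxypentadec-1-yn-4-yl]oxy}dimethylsilane F6. n-BuLi in THF at −78 °C forms [(4R,14S)-4-(tert-butyldimethylsilyloxy)-14-methoxypentadec-1-yn-1-yl]lithium F7, which methyl chloroformate acylates to 11.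

Step 11. The Lewis acid may also attack the secondary alkyl methyl ether, or demethylation may stop at partial conversion. The fallback never makes an aryl methyl ether; it sets out from 11 and returns at 21. Commercial dimedone (5,5-dimethylcyclohexane-1,3-dione) with TMSOTf and Et3N in Et2O gives 5,5-dimethyl-1,3-bis(trimethylsilyloxy)cyclohexa-1,3-diene F8. Heated with 11 at about 140 °C it should add to the triple bond in the same polarity-matched sense to give methyl 3-[(2R,12S)-2-(tert-butyldimethylsilyloxy)-12-methoxytridecyl]-8,8-dimethyl-1,5-bis(trimethylsilyloxy)bicyclo[2.2.2]octa-2,5-diene-2-carboxylate F9. This adduct loses 2-methylpropene by retro-Diels–Alder (Alder–Rickert) cleavage to give methyl 2-[(2R,12S)-2-(tert-butyldimethylsilyloxy)-12-methoxytridecyl]-4,6-bis(trimethylsilyloxy)benzoate F10. Dilute acid work-up gives methyl 2-[(2R,12S)-2-(tert-butyldimethylsilyloxy)-12-methoxytridecyl]-4,6-dihydroxybenzoate F11. The conditions of step 10 then lead, through methyl 2,4-dihydroxy-6-[(2R,12S)-2-hydroxy-12-methoxytridecyl]benzoate F12, directly to 21.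

**Further compounds**

F1 | step 9 | 3,5-bis(benzyloxy)phenylmagnesium bromide | Br[Mg]c1cc(OCc2ccccc2)cc(OCc2ccccc2)c1
F2 | step 9 | (2R,12S)-1-[3,5-bis(benzyloxy)phenyl]-12-methoxytridecan-2-ol | CO[C@@H](C)CCCCCCCCC[C@@H](O)Cc1cc(OCc2ccccc2)cc(OCc2ccccc2)c1
F3 | step 9 | (2R,12S)-1-[3,5-bis(benzyloxy)-2-bromophenyl]-12-methoxytridecan-2-ol | CO[C@@H](C)CCCCCCCCC[C@@H](O)Cc1cc(OCc2ccccc2)cc(OCc2ccccc2)c1Br
F4 | step 9 | (3R)-6,8-bis(benzyloxy)-3-[(10S)-10-methoxyundecyl]isochroman-1-one | CO[C@@H](C)CCCCCCCCC[C@@H]1Cc2cc(OCc3ccccc3)cc(OCc3ccccc3)c2C(=O)O1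
F5 | step 5 | (4R,14S)-14-methoxypentadec-1-yn-4-ol | CO[C@@H](C)CCCCCCCCC[C@@H](O)CC#C
F6 | step 5 | tert-butyl{[(4R,14S)-14-methoxypentadec-1-yn-4-yl]oxy}dimethylsilane | CO[C@@H](C)CCCCCCCCC[C@@H](O[Si](C)(C)C(C)(C)C)CC#C
F7 | step 5 | [(4R,14S)-4-(tert-butyldimethylsilyloxy)-14-methoxypentadec-1-yn-1-yl]lithium | CO[C@@H](C)CCCCCCCCC[C@@H](O[Si](C)(C)C(C)(C)C)CC#C[Li]
F8 | step 11 | 5,5-dimethyl-1,3-bis(trimethylsilyloxy)cyclohexa-1,3-diene | CC1(C)CC(O[Si](C)(C)C)=CC(O[Si](C)(C)C)=C1
F9 | step 11 | methyl 3-[(2R,12S)-2-(tert-butyldimethylsilyloxy)-12-methoxytridecyl]-8,8-dimethyl-1,5-bis(trimethylsilyloxy)bicyclo[2.2.2]octa-2,5-diene-2-carboxylate | CO[C@@H](C)CCCCCCCCC[C@@H](O[Si](C)(C)C(C)(C)C)CC1=C(C(=O)OC)C2(O[Si](C)(C)C)C=C(O[Si](C)(C)C)C1C(C)(C)C2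
F10 | step 11 | methyl 2-[(2R,12S)-2-(tert-butyldimethylsilyloxy)-12-methoxytridecyl]-4,6-bis(trimethylsilyloxy)benzoate | CO[C@@H](C)CCCCCCCCC[C@@H](O[Si](C)(C)C(C)(C)C)Cc1cc(O[Si](C)(C)C)cc(O[Si](C)(C)C)c1C(=O)OC
F11 | step 11 | methyl 2-[(2R,12S)-2-(tert-butyldimethylsilyloxy)-12-methoxytridecyl]-4,6-dihydroxybenzoate | CO[C@@H](C)CCCCCCCCC[C@@H](O[Si](C)(C)C(C)(C)C)Cc1cc(O)cc(O)c1C(=O)OC
F12 | step 11 | methyl 2,4-dihydroxy-6-[(2R,12S)-2-hydroxy-12-methoxytridecyl]benzoate | CO[C@@H](C)CCCCCCCCC[C@@H](O)Cc1cc(O)cc(O)c1C(=O)OC
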